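**Assumption:** the target is a planar, achiral isoflavone with no stereocentre, so there is no enantiomer to select; the stereocentres of intermediates 10, 12, 13 and 14 form racemic and are all erased in step 10.

**Retrosynthetic overview**
- The pyranone ring is formed last: O1–C2 closure of an o-hydroxyaryl β-keto dimethyl acetal with loss of MeOH, right after global O-debenzylation. Both benzene rings are bought.
- The β-keto acetal (3-aryl skeleton) comes from oxidative 1,2-aryl migration of a fully O-benzylated chalcone.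
- The chalcone comes from a Claisen–Schmidt aldol condensation of A-ring acetophenone 5 with B-ring benzaldehyde 9; this is the fragment-joining C–C bond.
- Acetophenone 5 comes from gallacetophenone (selective benzylation, C5 bromination, Cu methoxylation, benzylation).
- Aldehyde 9 comes from 5-bromovanillin (Cu hydroxylation, selective 4-O-methylation, benzylation).

**Route**

Step 1
Reactants: 1 1-(2,3,4-trihydroxyphenyl)ethanone (gallacetophenone)
Product: 2 1-[3,4-bis(benzyloxy)-2-hydroxyphenyl]ethanone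
Conditions: BnBr (2.1 equiv), K2CO3 (2.2 equiv), acetone, reflux, 12 h
Reagents that add atoms: benzyl bromide, BrCc1ccccc1
Why: Williamson etherification in which the 4-OH and 3-OH react, while the 2-OH is hydrogen-bonded to the acetyl C=O and is not alkylated by weak base in acetone.

Step 2
Reactants: 2 1-[3,4-bis(benzyloxy)-2-hydroxyphenyl]ethanone
Product: 3 1-[3,4-bis(benzyloxy)-5-bromo-2-hydroxyphenyl]ethanone
Conditions: NBS (1.05 equiv), MeCN, 0 °C to rt
Reagents that add atoms: N-bromosuccinimide, O=C1CCC(=O)N1Br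
Why: Electrophilic aromatic bromination goes to C5, which is para to the free phenol and ortho to a benzyloxy group, whereas the only other free position (C6) is ortho to the deactivating acetyl.

Step 3
Reactants: 3 1-[3,4-bis(benzyloxy)-5-bromo-2-hydroxyphenyl]ethanone
Product: 4 1-[3,4-bis(benzyloxy)-2-hydroxy-5-methoxyphenyl]ethanone
Conditions: NaOMe (6 equiv, 25% in MeOH), CuBr (0.2 equiv), DMF, 110 °C, N2; then aq. HCl
Reagents that add atoms: sodium methoxide, [Na+].[O-]C
Why: Ullmann-type copper-catalysed methoxylation of the aryl bromide; the substrate reacts as its phenoxide, which suppresses enolisation and aldol chemistry of the ketone, and benzyl ethers are inert to methoxide.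

Step 4
Reactants: 4 1-[3,4-bis(benzyloxy)-2-hydroxy-5-methoxyphenyl]ethanone
Product: 5 1-[2,3,4-tris(benzyloxy)-5-methoxyphenyl]ethanone
Conditions: BnBr (1.3 equiv), K2CO3 (2 equiv), KI (cat.), DMF, 70 °C
Reagents that add atoms: benzyl bromide, BrCc1ccccc1
Why: Williamson etherification under forcing polar aprotic conditions breaks the chelate and caps the last phenol, so no free p-methoxyphenol is present in the later oxidation.

Step 5
Reactants: 6 3-bromo-4-hydroxy-5-methoxybenzaldehyde (5-bromovanillin)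
Product: 7 3,4-dihydroxy-5-methoxybenzaldehyde (5-hydroxyvanillin)
Conditions: NaOH (8 equiv), Cu powder (5 mol %), H2O, reflux, N2, 24 h; then HCl
Reagents that add atoms: sodium hydroxide, [Na+].[OH-]
Why: Copper-catalysed (Ullmann-type) hydroxylation of the aryl bromide ortho to a phenoxide; the para-phenoxide makes the aldehyde a vinylogous carboxylate and protects it from Cannizzaro reaction.

Step 6
Reactants: 7 3,4-dihydroxy-5-methoxybenzaldehyde
Product: 8 3-hydroxy-4,5-dimethoxybenzaldehyde
Conditions: MeI (1.05 equiv), Li2CO3 (1.2 equiv), DMF, 40 °C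
Reagents that add atoms: iodomethane, CI
Why: Regioselective Williamson methylation, because the 4-OH para to the formyl group is clearly the more acidic phenol and is the only one ionised by the weak base.

Step 7
Reactants: 8 3-hydroxy-4,5-dimethoxybenzaldehyde
Product: 9 3-(benzyloxy)-4,5-dimethoxybenzaldehyde
Conditions: BnBr (1.2 equiv), K2CO3 (1.5 equiv), DMF, rt
Reagents that add atoms: benzyl bromide, BrCc1ccccc1
Why: Simple Williamson etherification of the one remaining phenol.

Step 8
Reactants: 5 1-[2,3,4-tris(benzyloxy)-5-methoxyphenyl]ethanone; 9 3-(benzyloxy)-4,5-dimethoxybenzaldehyde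
Product: 11 (E)-3-[3-(benzyloxy)-4,5-dimethoxyphenyl]-1-[2,3,4-tris(benzyloxy)-5-methoxyphenyl]prop-2-en-1-one, via β-hydroxy ketone aldol adduct 10 (not isolated)
Conditions: KOH (50% aq., 4 equiv), EtOH–THF (3:1), rt, 24–36 h
Reagents that add atoms: none
Why: Claisen–Schmidt crossed aldol condensation in which only the ketone can enolise and only the aldehyde can accept; E1cB dehydration gives the conjugated E-enone, and with no free phenol no flavanone can form.

Step 9
Reactants: 11 (E)-3-[3-(benzyloxy)-4,5-dimethoxyphenyl]-1-[2,3,4-tris(benzyloxy)-5-methoxyphenyl]prop-2-en-1-one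
Product: 12 2-[3-(benzyloxy)-4,5-dimethoxyphenyl]-3,3-dimethoxy-1-[2,3,4-tris(benzyloxy)-5-methoxyphenyl]propan-1-one
Conditions: Tl(NO3)3·3H2O (1.2 equiv), MeOH–HC(OMe)3 (1:1, orthoformate as drying co-solvent), CH2Cl2 co-solvent, rt, 16 h
Reagents that add atoms: methanol, CO
Why: Thallium(III)-mediated oxidative rearrangement of a chalcone: methoxythallation, 1,2-shift of the electron-rich p-methoxy-bearing B ring from Cβ to Cα with loss of Tl(I), and trapping of the oxocarbenium ion by methanol; the new C2 stereocentre is racemic and is erased in step 10.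

Step 10
Reactants: 12 2-[3-(benzyloxy)-4,5-dimethoxyphenyl]-3,3-dimethoxy-1-[2,3,4-tris(benzyloxy)-5-methoxyphenyl]propan-1-one
Product: 15 7,8-dihydroxy-3-(3-hydroxy-4,5-dimethoxyphenyl)-6-methoxy-4H-chromen-4-one, via tetraphenol dimethyl acetal 13 (not isolated), via 2-methoxyisoflavanone 14 (not isolated)
Conditions: H2 (1 atm), 10% Pd/C, EtOAc–MeOH (1:1), rt; filter under N2; then conc. HCl (10% v/v), degassed MeOH, 60 °C, 2 h
Reagents that add atoms: none
Why: Neutral hydrogenolysis removes the four benzyl ethers without touching the aryl ketone or acetal; acid then drives transacetalisation by the freed 2'-OH and elimination of methanol to the conjugated chromen-4-one, leaving no stereocentre.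

**Compound list**
1 | 1-(2,3,4-trihydroxyphenyl)ethanone (gallacetophenone) | CC(=O)c1ccc(O)c(O)c1O | starting material
2 | 1-[3,4-bis(benzyloxy)-2-hydroxyphenyl]ethanone | CC(=O)c1ccc(OCc2ccccc2)c(OCc2ccccc2)c1O | intermediate
3 | 1-[3,4-bis(benzyloxy)-5-bromo-2-hydroxyphenyl]ethanone | CC(=O)c1cc(Br)c(OCc2ccccc2)c(OCc2ccccc2)c1O | intermediate
4 | 1-[3,4-bis(benzyloxy)-2-hydroxy-5-methoxyphenyl]ethanone | CC(=O)c1cc(OC)c(OCc2ccccc2)c(OCc2ccccc2)c1O | intermediate
5 | 1-[2,3,4-tris(benzyloxy)-5-methoxyphenyl]ethanone | CC(=O)c1cc(OC)c(OCc2ccccc2)c(OCc2ccccc2)c1OCc1ccccc1 | intermediate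
6 | 3-bromo-4-hydroxy-5-methoxybenzaldehyde (5-bromovanillin) | COc1cc(C=O)cc(Br)c1O | starting material
7 | 3,4-dihydroxy-5-methoxybenzaldehyde (5-hydroxyvanillin) | COc1cc(C=O)cc(O)c1O | intermediate
8 | 3-hydroxy-4,5-dimethoxybenzaldehyde | COc1cc(C=O)cc(O)c1OC | intermediate
9 | 3-(benzyloxy)-4,5-dimethoxybenzaldehyde | COc1cc(C=O)cc(OCc2ccccc2)c1OC | intermediate
10 | 3-[3-(benzyloxy)-4,5-dimethoxyphenyl]-3-hydroxy-1-[2,3,4-tris(benzyloxy)-5-methoxyphenyl]propan-1-one (racemic aldol adduct, not isolated) | COc1cc(C(=O)CC(O)c2cc(OC)c(OC)c(OCc3ccccc3)c2)c(OCc2ccccc2)c(OCc2ccccc2)c1OCc1ccccc1 | intermediate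
11 | (E)-3-[3-(benzyloxy)-4,5-dimethoxyphenyl]-1-[2,3,4-tris(benzyloxy)-5-methoxyphenyl]prop-2-en-1-one | COc1cc(C(=O)/C=C/c2cc(OC)c(OC)c(OCc3ccccc3)c2)c(OCc2ccccc2)c(OCc2ccccc2)c1OCc1ccccc1 | intermediate
12 | 2-[3-(benzyloxy)-4,5-dimethoxyphenyl]-3,3-dimethoxy-1-[2,3,4-tris(benzyloxy)-5-methoxyphenyl]propan-1-one (racemic) | COc1cc(C(=O)C(C(OC)OC)c2cc(OC)c(OC)c(OCc3ccccc3)c2)c(OCc2ccccc2)c(OCc2ccccc2)c1OCc1ccccc1 | intermediate
13 | 2-(3-hydroxy-4,5-dimethoxyphenyl)-3,3-dimethoxy-1-(2,3,4-trihydroxy-5-methoxyphenyl)propan-1-one (racemic, not isolated) | COc1cc(C(=O)C(C(OC)OC)c2cc(OC)c(OC)c(O)c2)c(O)c(O)c1O | intermediate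
14 | 7,8-dihydroxy-3-(3-hydroxy-4,5-dimethoxyphenyl)-2,6-dimethoxychroman-4-one (racemic diastereomer mixture, not isolated) | COc1cc2c(c(O)c1O)OC(OC)C(C2=O)c1cc(O)c(OC)c(OC)c1 | intermediate
15 | 7,8-dihydroxy-3-(3-hydroxy-4,5-dimethoxyphenyl)-6-methoxy-4H-chromen-4-one | COc1cc2c(=O)c(-c3cc(O)c(OC)c(OC)c3)coc2c(O)c1O | target

**Step count**
Total steps: 10. Longest linear sequence: 7 steps (steps 1, 2, 3, 4, 8, 9, 10; compounds 1, 2, 3, 4, 5, 11, 12, 15). The B-ring branch (steps 5, 6, 7) joins at step 8.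

**Three steps most likely to fail, with fallbacks**

Step 9 (thallium oxidative rearrangement). The risks are incomplete aryl migration or oxidative damage to the electron-rich rings. The fallback sets out from chalcone 11 and comes back to the route at target 15, using the chalcone-epoxide route instead of an oxidative aryl shift. Weitz–Scheffer epoxidation of 11 (30% H2O2, NaOH, MeOH–THF, 0 °C) gives the racemic trans-epoxide [3-[3-(benzyloxy)-4,5-dimethoxyphenyl]oxiran-2-yl][2,3,4-tris(benzyloxy)-5-methoxyphenyl]methanone F5. Brief treatment with BF3·OEt2 (CH2Cl2, 0 °C, minutes) opens the epoxide at the benzylic carbon and triggers a 1,2-acyl shift to the α-formyl deoxybenzoin 2-[3-(benzyloxy)-4,5-dimethoxyphenyl]-3-oxo-3-[2,3,4-tris(benzyloxy)-5-methoxyphenyl]propanal F6. Hydrogenolysis (H2, Pd/C, EtOAc–MeOH) removes the four benzyl groups, and the freed 2'-OH closes onto the aldehyde to give the hemiacetal 2,7,8-trihydroxy-3-(3-hydroxy-4,5-dimethoxyphenyl)-6-methoxychroman-4-one F7. Warming F7 with HCl in MeOH dehydrates it to 15.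

Step 3 (copper methoxylation next to an enolisable ketone). The risks are hydrodebromination and base-mediated self-condensation. The fallback sets out from bromide 3 and comes back at compound 4, installing the oxygen through boron instead of copper. Miyaura borylation (B2pin2, PdCl2(dppf), KOAc, dioxane, 90 °C) gives 1-[3,4-bis(benzyloxy)-2-hydroxy-5-(4,4,5,5-tetramethyl-1,3,2-dioxaborolan-2-yl)phenyl]ethanone F1. Oxidation of the C–B bond with N-methylmorpholine N-oxide (THF, 60 °C, N2), which spares the ketone, gives the hydroquinone 1-[3,4-bis(benzyloxy)-2,5-dihydroxyphenyl]ethanone F2. MeI (1.05 equiv) with K2CO3 in acetone at rt methylates only the non-chelated 5-OH of F2 and delivers 4.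

Step 6 (regioselective mono-methylation of a catechol). The risks are 3-O-methyl and dimethyl by-products. The fallback sets out from 5-bromovanillin 6 and comes back at compound 8, so that the methylation needs no selectivity and steps 5 and 6 are both bypassed. Exhaustive methylation of 6 (MeI, K2CO3, DMF) gives 3-bromo-4,5-dimethoxybenzaldehyde F3. Miyaura borylation (B2pin2, PdCl2(dppf), KOAc, dioxane, 90 °C) gives 3,4-dimethoxy-5-(4,4,5,5-tetramethyl-1,3,2-dioxaborolan-2-yl)benzaldehyde F4. Oxidation of F4 with N-methylmorpholine N-oxide (THF, 60 °C), which leaves the aldehyde alone, gives 8.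

**Further compounds**
F1 | step 3 | 1-[3,4-bis(benzyloxy)-2-hydroxy-5-(4,4,5,5-tetramethyl-1,3,2-dioxaborolan-2-yl)phenyl]ethanone | CC(=O)c1cc(B2OC(C)(C)C(C)(C)O2)c(OCc2ccccc2)c(OCc2ccccc2)c1O
F2 | step 3 | 1-[3,4-bis(benzyloxy)-2,5-dihydroxyphenyl]ethanone | CC(=O)c1cc(O)c(OCc2ccccc2)c(OCc2ccccc2)c1O
F3 | step 6 | 3-bromo-4,5-dimethoxybenzaldehyde | COc1cc(C=O)cc(Br)c1OC
F4 | step 6 | 3,4-dimethoxy-5-(4,4,5,5-tetramethyl-1,3,2-dioxaborolan-2-yl)benzaldehyde | COc1cc(C=O)cc(B2OC(C)(C)C(C)(C)O2)c1OC
F5 | step 9 | [3-[3-(benzyloxy)-4,5-dimethoxyphenyl]oxiran-2-yl][2,3,4-tris(benzyloxy)-5-methoxyphenyl]methanone (racemic trans; the (2S,3R) enantiomer is drawn) | COc1cc(C(=O)[C@H]2O[C@@H]2c2cc(OC)c(OC)c(OCc3ccccc3)c2)c(OCc2ccccc2)c(OCc2ccccc2)c1OCc1ccccc1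
F6 | step 9 | 2-[3-(benzyloxy)-4,5-dimethoxyphenyl]-3-oxo-3-[2,3,4-tris(benzyloxy)-5-methoxyphenyl]propanal (racemic; largely enolised) | COc1cc(C(=O)C(C=O)c2cc(OC)c(OC)c(OCc3ccccc3)c2)c(OCc2ccccc2)c(OCc2ccccc2)c1OCc1ccccc1
F7 | step 9 | 2,7,8-trihydroxy-3-(3-hydroxy-4,5-dimethoxyphenyl)-6-methoxychroman-4-one (racemic diastereomer mixture) | COc1cc2c(c(O)c1O)OC(O)C(C2=O)c1cc(O)c(OC)c(OC)c1
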